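Both proposed steps use D and Z one for one, so the part of the charged D missing from the readings of D and E is Q, and the Z used equals the D used.

the same everywhere: D 0.066 M
- violet: Z 0.132 M; the very flask that is asked about, followed so far
- teal: Z 0.20 M; run made earlier
- flask: Z 0.132 M; time 6.0 min

violet run (percent of the D charged)

| time / s | E / % | D / % |
|---|---|---|
| 10.0 | 27.7 | 71.9 |
| 12.0 | 30.2 | 68.6 |
| 20.0 | 35.3 | 63.0 |
| 30.0 | 37.3 | 59.4 |

teal run (percent of the D charged)

| time / min | E / % | D / % |
|---|---|---|
| 0.333 | 46.1 | 50.6 |
| 0.667 | 47.6 | 46.6 |
| 1.00 | 45.9 | 44.1 |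
| 1.33 | 45.2 | 43.8 |
| 1.50 | 45.2 | 41.6 |
| 2.00 | 42.7 | 41.0 |
| 2.50 | 41.1 | 39.6 |

(each reading ± 0.5 percentage points)

- steps that have been proposed: D + Z <-> E; D + Z -> Q

* time up to 6.0 min at which E stands highest
* the amount of E, in percent of the D charged, at that time
* earliest time at which at least nineteen twentieths of that best amount are there, in min
* latest time at which they still are, in min

The next flask repeats the violet charge, so the decision left is when to stop it, and that hangs on how high E can stand. At the top of E its net rate is zero, so the forward rate of the first step equals the back rate. Dividing one by the other removes time and leaves the balance number K = cE/(cD·cZ), the equilibrium constant. The late teal readings give 6.47 L mol⁻¹ at 2.00 min and 6.48 L mol⁻¹ at 2.50 min; the second is carried, as a reading with its scatter.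

Solving K for the violet charge with Q at zero gives a ceiling for E of 40.5%. At 30.0 s, violet already holds 3.30% as Q. That leaves 0.0638 M for cD + cE and 0.130 M for cZ + cE, and the ceiling drops to 39.0%. The reading of E there is 37.3%, lower than that, so this reckoning puts the top between that reading and that lowered ceiling. Teal's E fell from 47.6% at 0.667 min to 41.1% at 2.50 min, so the violet charge should be stopped well before 6.0 min. This reckoning gives no exact time.

The forecast, holding that “E peaks when the relaxation gap closes”, puts the top at 38% at 0.8 min, with the window from 0.4 min to 1.65 min.

The flask gives 37.5% at 0.673 min, with the window from 0.373 min to 1.49 min.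

    D + Z ⇌ E (K = 6.30 L mol⁻¹, k = 0.357 L mol⁻¹ s⁻¹)
    D + Z → Q (k = 0.0176 L mol⁻¹ s⁻¹)

That top is 92.6% of the ceiling reckoned from the K read off teal, with Q at 5.27% at 0.672 min. The neighbour charged with 0.53 M of Z takes the same reckoning: the K read off teal gives it a reckoned ceiling of 75.7%, and its E tops out at 70.2%, which is 92.7% of that reckoned ceiling. At 6.00 min this neighbour holds 35.2% as E beside 53.3% as Q.

The runs are calculated on assumed constants; the scatter is artificial.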